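**Plan**

- Retrosynthesis: the three aryl O–CH3 bonds are cut last. Ring C (the 4-hydroxy-2-pyrone) is cut at its lactone C–O bond and at the bond between the side-chain carbonyl and the methyl carbon of a dioxinone, which leaves an arylacetic acid.
- Ring B is cut at C1'–C2' and C1'–C6'. C1' sits on chromone C2 between the oxygen-bearing C2' and the alkyl-bearing C6', so it can be the acidic 2-methyl carbon of a 2-methylchromone; C2'–C6', with the 2',4'-oxygens and the C6' chain, map onto a 2,4-dimethoxy-6-alkylpyrylium ring.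
- Forward: the chromone (ring A and the pyranone ring) is closed first from an acetophenone, and the pyrylium salt is made from 4-methoxy-6-methyl-2-pyrone. Ring B is then built between the two, ring C is closed last from a keto-dioxinone, and the methyl ethers are removed.
- Stereochemistry: the target has no stereocentre and no configured double bond, so nothing has to be set.

Key step: step 6

Assumption: in the ring-forming step both α-carbons of the pyrylium ring are productive sites of attack; the route is written for attack at the alkyl-bearing α-carbon, and product of the other mode merges one step later.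

Step 1
Reactants: 1 1-(2,4-dihydroxy-6-methylphenyl)ethanone
Product: 2 1-(2-hydroxy-4-methoxy-6-methylphenyl)ethanone
Conditions: MeI (1.05 equiv), K2CO3, acetone, 56 °C
Reagents that add atoms: iodomethane, CI
Why: Williamson etherification; the C2 hydroxyl is held in a hydrogen bond to the acetyl carbonyl and is the less acidic one, so one equivalent of MeI should alkylate only the C4 phenoxide.

Step 2
Reactants: 2 1-(2-hydroxy-4-methoxy-6-methylphenyl)ethanone
Product: 4 7-methoxy-2,5-dimethyl-4H-chromen-4-one, via diketone 3 (not isolated)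
Conditions: NaH, EtOAc, THF, 65 °C; then conc. HCl, MeOH, 65 °C
Reagents that add atoms: ethyl acetate, CCOC(C)=O
Why: Crossed Claisen condensation of the phenoxide–enolate of 2 with ethyl acetate should give diketone 3, and acid then closes the phenol onto the distal carbonyl with loss of water, the classical cyclodehydration route to 2-methylchromones.

Step 3
Reactants: 5 4-methoxy-6-methyl-2H-pyran-2-one
Product: 7 6-(2-hydroxyethyl)-4-methoxy-2H-pyran-2-one, via lithium dienolate 6 (not isolated)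
Conditions: LiN(SiMe3)2, THF, −78 °C; CH2O (gas, from cracked paraformaldehyde), −78 °C; AcOH
Reagents that add atoms: formaldehyde, C=O
Why: Kinetic deprotonation of the C6 methyl group of 4-methoxy-2-pyrones gives a dienolate that reacts with aldehydes at the exocyclic carbon, here a vinylogous aldol addition to monomeric formaldehyde.

Step 4
Reactants: 7 6-(2-hydroxyethyl)-4-methoxy-2H-pyran-2-one
Product: 8 4-methoxy-6-[2-(triisopropylsilyloxy)ethyl]-2H-pyran-2-one
Conditions: TIPSCl, imidazole, DMF, 25 °C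
Reagents that add atoms: chlorotri(propan-2-yl)silane, CC(C)[Si](Cl)(C(C)C)C(C)C
Why: Standard silylation of a primary alcohol; the bulky silyl ether is chosen because it should survive the oxonium salt and methoxide of the next steps and leaves the side chain without a second activating group.

Step 5
Reactants: 8 4-methoxy-6-[2-(triisopropylsilyloxy)ethyl]-2H-pyran-2-one
Product: 9 2,4-dimethoxy-6-[2-(triisopropylsilyloxy)ethyl]pyrylium tetrafluoroborate
Conditions: Me3OBF4, CH2Cl2, 25 °C; precipitation with dry Et2O, used directly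
Reagents that add atoms: trimethyloxonium tetrafluoroborate, C[O+](C)C.F[B-](F)(F)F
Why: Meerwein O-methylation of the 2-pyrone carbonyl oxygen is a known entry to 2-alkoxypyrylium salts, the aromatic cation being the driving force and the hindered silyl ether oxygen a poor competitor.

Step 6
Reactants: 4 7-methoxy-2,5-dimethyl-4H-chromen-4-one; 9 2,4-dimethoxy-6-[2-(triisopropylsilyloxy)ethyl]pyrylium tetrafluoroborate
Product: 14 2-[2-hydroxy-4-methoxy-6-[2-(triisopropylsilyloxy)ethyl]phenyl]-7-methoxy-5-methyl-4H-chromen-4-one, via lithium dienolate 10 (not isolated), via silyl dienol ether 11 (not isolated), via 2H-pyran adduct 12 (not isolated), via dienyl ester 13 (not isolated)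
Conditions: 4, LiN(SiMe3)2, THF, −78 °C; TBSOTf, −78 → 0 °C; then 9 in CH2Cl2, −78 → 0 °C; NaOMe, MeOH, 0 → 25 °C; AcOH
Reagents that add atoms: none
Why: Proposed new method: silyl dienol ether 11, a neutral π-nucleophile that cannot deprotonate the side chain of 9, should add through its exocyclic CH2 (Mukaiyama-type cation–enol ether combination) to C6 of the pyrylium ring, the only α- or γ-carbon without an alkoxy donor, forming the C1'–C6' bond in 2H-pyran 12. Methoxide then removes the silyl group, the 2H-pyran opens electrocyclically to dienyl ester 13, and the deprotonated chromonyl CH2 attacks the ester carbonyl in a 6-exo-trig Claisen (Dieckmann-type) closure that forms C1'–C2'; loss of methanol and enolisation give the aromatic ring B with its C2' phenol. The closest known reaction types are the conversion of 2,4,6-triarylpyrylium salts into benzenes by CH-acids such as nitromethane and the addition of benzylic carbanions to 2,4-dimethoxypyrylium salts. No stereocentre remains, because the quaternary carbon of 12 becomes the aromatic C6'. The step needs α- over γ-attack on the cation and reaction at the 2-methyl and not the 5-methyl group of 4: the first is favoured by the C4 methoxy donor and eased by the fact that attack at the other α-carbon (C2) also ends in ring B (aldol closure to the 2'-methyl ether that the next step makes anyway), the second by the vinylogous activation of the 2-methyl group by the chromone carbonyl.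

Step 7
Reactants: 14 2-[2-hydroxy-4-methoxy-6-[2-(triisopropylsilyloxy)ethyl]phenyl]-7-methoxy-5-methyl-4H-chromen-4-one
Product: 15 2-[2,4-dimethoxy-6-[2-(triisopropylsilyloxy)ethyl]phenyl]-7-methoxy-5-methyl-4H-chromen-4-one
Conditions: MeI, K2CO3, DMF, 25 °C
Reagents that add atoms: iodomethane, CI
Why: Williamson methylation of the only free phenol protects C2'–OH for the enolate chemistry ahead and would merge any 2'-methyl ether from step 6 into a single compound.

Step 8
Reactants: 15 2-[2,4-dimethoxy-6-[2-(triisopropylsilyloxy)ethyl]phenyl]-7-methoxy-5-methyl-4H-chromen-4-one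
Product: 16 2-[2-(2-hydroxyethyl)-4,6-dimethoxyphenyl]-7-methoxy-5-methyl-4H-chromen-4-one
Conditions: TBAF, THF, 0 → 25 °C
Reagents that add atoms: none
Why: Fluoride-induced silyl ether cleavage driven by the strong Si–F bond; no other group in 15 is fluoride-labile.

Step 9
Reactants: 16 2-[2-(2-hydroxyethyl)-4,6-dimethoxyphenyl]-7-methoxy-5-methyl-4H-chromen-4-one
Product: 17 2-[3,5-dimethoxy-2-(7-methoxy-5-methyl-4-oxo-4H-chromen-2-yl)phenyl]acetic acid
Conditions: TEMPO (cat.), PhI(OAc)2 (2.5 equiv), MeCN/H2O 1:1, 25 °C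
Reagents that add atoms: water, O
Why: The oxoammonium-mediated (TEMPO/PhI(OAc)2) oxidation takes a primary alcohol through the aldehyde hydrate to the carboxylic acid without strong acid or halogenating species, so the electron-rich ring B and the chromone should be left alone.

Step 10
Reactants: 17 2-[3,5-dimethoxy-2-(7-methoxy-5-methyl-4-oxo-4H-chromen-2-yl)phenyl]acetic acid; 18 2,2,6-trimethyl-4H-1,3-dioxin-4-one
Product: 21 6-[3-[3,5-dimethoxy-2-(7-methoxy-5-methyl-4-oxo-4H-chromen-2-yl)phenyl]-2-oxopropyl]-2,2-dimethyl-4H-1,3-dioxin-4-one, via acyl imidazole 19 (not isolated), via lithium dienolate 20 (not isolated)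
Conditions: 17, CDI, THF, 25 °C; added to 18, LiN(SiMe3)2 (3 equiv each), THF, −78 °C; AcOH
Reagents that add atoms: none
Why: γ-Acylation of the lithium dienolate of the dioxinone by an acyl imidazole (a vinylogous crossed Claisen condensation) is a standard entry to 6-(2-oxoalkyl)dioxinones; excess dienolate absorbs the acidic product, and the hindered 2-arylchromone is not expected to be attacked.

Step 11
Reactants: 21 6-[3-[3,5-dimethoxy-2-(7-methoxy-5-methyl-4-oxo-4H-chromen-2-yl)phenyl]-2-oxopropyl]-2,2-dimethyl-4H-1,3-dioxin-4-one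
Product: 23 2-[2-[(4-hydroxy-2-oxo-2H-pyran-6-yl)methyl]-4,6-dimethoxyphenyl]-7-methoxy-5-methyl-4H-chromen-4-one, via acylketene 22 (not isolated)
Conditions: toluene, 110 °C
Reagents that add atoms: none
Why: Thermal retro-[4+2] loss of acetone from the dioxinone gives acylketene 22, which the enol oxygen of the neighbouring ketone traps to close ring C, the established dioxinone route to 4-hydroxy-2-pyrones.

Step 12
Reactants: 23 2-[2-[(4-hydroxy-2-oxo-2H-pyran-6-yl)methyl]-4,6-dimethoxyphenyl]-7-methoxy-5-methyl-4H-chromen-4-one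
Product: 24 2-[2,4-dihydroxy-6-[(4-hydroxy-2-oxo-2H-pyran-6-yl)methyl]phenyl]-7-hydroxy-5-methyl-4H-chromen-4-one
Conditions: BBr3 (excess), CH2Cl2, −78 → 25 °C; then MeOH, H2O
Reagents that add atoms: none
Why: Lewis-acid cleavage of aryl methyl ethers by BBr3 (through aryloxyboron bromides and bromomethane) is routine for methoxychromones, and the chromone and hydroxypyrone carbonyls are only complexed and are set free on hydrolysis.

**Compound list**

1 | 1-(2,4-dihydroxy-6-methylphenyl)ethanone | CC(=O)c1c(C)cc(O)cc1O | starting material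
2 | 1-(2-hydroxy-4-methoxy-6-methylphenyl)ethanone | CC(=O)c1c(C)cc(OC)cc1O | intermediate
3 | 1-(2-hydroxy-4-methoxy-6-methylphenyl)butane-1,3-dione | CC(=O)CC(=O)c1c(C)cc(OC)cc1O | intermediate (not isolated)
4 | 7-methoxy-2,5-dimethyl-4H-chromen-4-one | Cc1cc(=O)c2c(C)cc(OC)cc2o1 | intermediate
5 | 4-methoxy-6-methyl-2H-pyran-2-one | Cc1cc(OC)cc(=O)o1 | starting material
6 | lithium 4-methoxy-6-methylidene-6H-pyran-2-olate | [Li+].C=C1C=C(OC)C=C([O-])O1 | intermediate (not isolated)
7 | 6-(2-hydroxyethyl)-4-methoxy-2H-pyran-2-one | COc1cc(CCO)oc(=O)c1 | intermediate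
8 | 4-methoxy-6-[2-(triisopropylsilyloxy)ethyl]-2H-pyran-2-one | COc1cc(CCO[Si](C(C)C)(C(C)C)C(C)C)oc(=O)c1 | intermediate
9 | 2,4-dimethoxy-6-[2-(triisopropylsilyloxy)ethyl]pyrylium tetrafluoroborate | COc1cc(OC)[o+]c(CCO[Si](C(C)C)(C(C)C)C(C)C)c1.F[B-](F)(F)F | intermediate
10 | lithium 7-methoxy-5-methyl-2-methylidene-2H-chromen-4-olate | [Li+].C=C1C=C([O-])c2c(C)cc(OC)cc2O1 | intermediate (not isolated)
11 | tert-butyl[(7-methoxy-5-methyl-2-methylidene-2H-chromen-4-yl)oxy]dimethylsilane | C=C1C=C(O[Si](C)(C)C(C)(C)C)c2c(C)cc(OC)cc2O1 | intermediate (not isolated)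
12 | 2-[[4,6-dimethoxy-2-[2-(triisopropylsilyloxy)ethyl]-2H-pyran-2-yl]methyl]-7-methoxy-5-methyl-4H-chromen-4-one (racemic) | COC1=CC(OC)=CC(CCO[Si](C(C)C)(C(C)C)C(C)C)(Cc2cc(=O)c3c(C)cc(OC)cc3o2)O1 | intermediate (not isolated)
13 | methyl (2E,4Z)-3-methoxy-5-[(7-methoxy-5-methyl-4-oxo-4H-chromen-2-yl)methyl]-7-(triisopropylsilyloxy)hepta-2,4-dienoate | COC(=O)/C=C(OC)\C=C(/Cc1cc(=O)c2c(C)cc(OC)cc2o1)CCO[Si](C(C)C)(C(C)C)C(C)C | intermediate (not isolated)
14 | 2-[2-hydroxy-4-methoxy-6-[2-(triisopropylsilyloxy)ethyl]phenyl]-7-methoxy-5-methyl-4H-chromen-4-one | Cc1cc(OC)cc2oc(-c3c(O)cc(OC)cc3CCO[Si](C(C)C)(C(C)C)C(C)C)cc(=O)c12 | intermediate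
15 | 2-[2,4-dimethoxy-6-[2-(triisopropylsilyloxy)ethyl]phenyl]-7-methoxy-5-methyl-4H-chromen-4-one | Cc1cc(OC)cc2oc(-c3c(OC)cc(OC)cc3CCO[Si](C(C)C)(C(C)C)C(C)C)cc(=O)c12 | intermediate
16 | 2-[2-(2-hydroxyethyl)-4,6-dimethoxyphenyl]-7-methoxy-5-methyl-4H-chromen-4-one | Cc1cc(OC)cc2oc(-c3c(OC)cc(OC)cc3CCO)cc(=O)c12 | intermediate
17 | 2-[3,5-dimethoxy-2-(7-methoxy-5-methyl-4-oxo-4H-chromen-2-yl)phenyl]acetic acid | Cc1cc(OC)cc2oc(-c3c(OC)cc(OC)cc3CC(=O)O)cc(=O)c12 | intermediate
18 | 2,2,6-trimethyl-4H-1,3-dioxin-4-one | CC1=CC(=O)OC(C)(C)O1 | starting material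
19 | 2-[2-[2-(1H-imidazol-1-yl)-2-oxoethyl]-4,6-dimethoxyphenyl]-7-methoxy-5-methyl-4H-chromen-4-one | Cc1cc(OC)cc2oc(-c3c(OC)cc(OC)cc3CC(=O)n3ccnc3)cc(=O)c12 | intermediate (not isolated)
20 | lithium 2,2-dimethyl-6-methylidene-6H-1,3-dioxin-4-olate | [Li+].C=C1C=C([O-])OC(C)(C)O1 | intermediate (not isolated)
21 | 6-[3-[3,5-dimethoxy-2-(7-methoxy-5-methyl-4-oxo-4H-chromen-2-yl)phenyl]-2-oxopropyl]-2,2-dimethyl-4H-1,3-dioxin-4-one | CC1(C)OC(=O)C=C(CC(=O)Cc2cc(OC)cc(OC)c2-c2cc(=O)c3c(C)cc(OC)cc3o2)O1 | intermediate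
22 | 6-[3,5-dimethoxy-2-(7-methoxy-5-methyl-4-oxo-4H-chromen-2-yl)phenyl]-3,5-dioxohex-1-en-1-one | O=C=CC(=O)CC(=O)Cc1cc(OC)cc(OC)c1-c1cc(=O)c2c(C)cc(OC)cc2o1 | intermediate (not isolated)
23 | 2-[2-[(4-hydroxy-2-oxo-2H-pyran-6-yl)methyl]-4,6-dimethoxyphenyl]-7-methoxy-5-methyl-4H-chromen-4-one | Cc1cc(OC)cc2oc(-c3c(OC)cc(OC)cc3Cc3cc(O)cc(=O)o3)cc(=O)c12 | intermediate
24 | 2-[2,4-dihydroxy-6-[(4-hydroxy-2-oxo-2H-pyran-6-yl)methyl]phenyl]-7-hydroxy-5-methyl-4H-chromen-4-one | Cc1cc(O)cc2oc(-c3c(O)cc(O)cc3Cc3cc(O)cc(=O)o3)cc(=O)c12 | target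

**Count and risks**

Total step count: 12. Longest linear sequence: 10 steps (5 → 7 → 8 → 9 → 14 → 15 → 16 → 17 → 21 → 23 → 24); the chromone branch 1 → 2 → 4 joins at step 6.

Steps most likely to fail:

Step 6 (carries the label). What may go wrong: addition of the silyl dienol ether at C4 followed by loss of methoxide to a methylenepyran, transfer of a methyl group from the cation to the nucleophile, or proton loss from the side chain of the cation, so that ring B is never closed. The fallback builds the 2-arylchromone by the classical diketone route; it sets out from 2 and comes back to the route at 15. Commercial 2-(3,5-dimethoxyphenyl)ethanol F1 is silylated (TIPSCl, imidazole) to [2-(3,5-dimethoxyphenyl)ethoxy]tri(propan-2-yl)silane F2. NBS in MeCN brominates the position para to one methoxy group and ortho to the chain, giving [2-(2-bromo-3,5-dimethoxyphenyl)ethoxy]tri(propan-2-yl)silane F3. Bromine–lithium exchange (n-BuLi, THF, −78 °C) and CO2 give 2,4-dimethoxy-6-[2-(triisopropylsilyloxy)ethyl]benzoic acid F4, which 1-chloro-N,N,2-trimethylprop-1-en-1-amine converts under neutral conditions into 2,4-dimethoxy-6-[2-(triisopropylsilyloxy)ethyl]benzoyl chloride F5. The phenoxide–enolate of 2 (LiN(SiMe3)2, 3 equiv, THF, −78 °C) is C-acylated by this chloride to 1-[2,4-dimethoxy-6-[2-(triisopropylsilyloxy)ethyl]phenyl]-3-(2-hydroxy-4-methoxy-6-methylphenyl)propane-1,3-dione F6, and catalytic TsOH in toluene at 80 °C closes the pyranone ring to 15.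

Step 10. What may go wrong: proton transfer from the enolisable acyl imidazole to the dienolate (ketene formation and self-condensation) in place of C-acylation. The fallback reverses the polarity of the coupling partner; it sets out from 16 and comes back at 21. Dess–Martin periodinane oxidises 16 to 2-[3,5-dimethoxy-2-(7-methoxy-5-methyl-4-oxo-4H-chromen-2-yl)phenyl]acetaldehyde F7. The silyl dienol ether [(2,2-dimethyl-6-methylidene-6H-1,3-dioxin-4-yl)oxy]trimethylsilane F8, made from 18 through 20 with TMSCl, adds in a BF3·OEt2-promoted vinylogous Mukaiyama aldol reaction (CH2Cl2, −78 °C). This gives racemic 6-[3-[3,5-dimethoxy-2-(7-methoxy-5-methyl-4-oxo-4H-chromen-2-yl)phenyl]-2-hydroxypropyl]-2,2-dimethyl-4H-1,3-dioxin-4-one F9, which Dess–Martin periodinane oxidises to 21.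

Step 12. What may go wrong: incomplete cleavage of the chromone 7-methoxy group, or degradation of the hydroxypyrone and the benzylic bridge under prolonged Lewis-acid treatment. The fallback moves the demethylation to the robust acid stage and exchanges the ethers for acetals that fall off under mild acid; it sets out from 17 and comes back at 24.
- BBr3 converts 17 into 2-[3,5-dihydroxy-2-(7-hydroxy-5-methyl-4-oxo-4H-chromen-2-yl)phenyl]acetic acid F10.
- MOMCl and i-Pr2NEt give methoxymethyl 2-[3,5-bis(methoxymethoxy)-2-[7-(methoxymethoxy)-5-methyl-4-oxo-4H-chromen-2-yl]phenyl]acetate F11.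
- LiOH in aqueous THF frees 2-[3,5-bis(methoxymethoxy)-2-[7-(methoxymethoxy)-5-methyl-4-oxo-4H-chromen-2-yl]phenyl]acetic acid F12.
- As in the main line, CDI gives the acyl imidazole 2-[2-[2-(1H-imidazol-1-yl)-2-oxoethyl]-4,6-bis(methoxymethoxy)phenyl]-7-(methoxymethoxy)-5-methyl-4H-chromen-4-one F13.
- Dienolate 20 is acylated to 6-[3-[3,5-bis(methoxymethoxy)-2-[7-(methoxymethoxy)-5-methyl-4-oxo-4H-chromen-2-yl]phenyl]-2-oxopropyl]-2,2-dimethyl-4H-1,3-dioxin-4-one F14.
- Heating in toluene passes through the acylketene 6-[3,5-bis(methoxymethoxy)-2-[7-(methoxymethoxy)-5-methyl-4-oxo-4H-chromen-2-yl]phenyl]-3,5-dioxohex-1-en-1-one F15 to 2-[2-[(4-hydroxy-2-oxo-2H-pyran-6-yl)methyl]-4,6-bis(methoxymethoxy)phenyl]-7-(methoxymethoxy)-5-methyl-4H-chromen-4-one F16.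
- 3 M HCl in THF at 40 °C removes the three acetals to give 24.

Further compounds
F1 | step 6 | 2-(3,5-dimethoxyphenyl)ethanol | COc1cc(CCO)cc(OC)c1
F2 | step 6 | [2-(3,5-dimethoxyphenyl)ethoxy]tri(propan-2-yl)silane | COc1cc(CCO[Si](C(C)C)(C(C)C)C(C)C)cc(OC)c1
F3 | step 6 | [2-(2-bromo-3,5-dimethoxyphenyl)ethoxy]tri(propan-2-yl)silane | COc1cc(OC)c(Br)c(CCO[Si](C(C)C)(C(C)C)C(C)C)c1
F4 | step 6 | 2,4-dimethoxy-6-[2-(triisopropylsilyloxy)ethyl]benzoic acid | COc1cc(OC)c(C(=O)O)c(CCO[Si](C(C)C)(C(C)C)C(C)C)c1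
F5 | step 6 | 2,4-dimethoxy-6-[2-(triisopropylsilyloxy)ethyl]benzoyl chloride | COc1cc(OC)c(C(Cl)=O)c(CCO[Si](C(C)C)(C(C)C)C(C)C)c1
F6 | step 6 | 1-[2,4-dimethoxy-6-[2-(triisopropylsilyloxy)ethyl]phenyl]-3-(2-hydroxy-4-methoxy-6-methylphenyl)propane-1,3-dione | COc1cc(C)c(C(=O)CC(=O)c2c(OC)cc(OC)cc2CCO[Si](C(C)C)(C(C)C)C(C)C)c(O)c1
F7 | step 10 | 2-[3,5-dimethoxy-2-(7-methoxy-5-methyl-4-oxo-4H-chromen-2-yl)phenyl]acetaldehyde | Cc1cc(OC)cc2oc(-c3c(OC)cc(OC)cc3CC=O)cc(=O)c12
F8 | step 10 | [(2,2-dimethyl-6-methylidene-6H-1,3-dioxin-4-yl)oxy]trimethylsilane | C=C1C=C(O[Si](C)(C)C)OC(C)(C)O1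
F9 | step 10 | 6-[3-[3,5-dimethoxy-2-(7-methoxy-5-methyl-4-oxo-4H-chromen-2-yl)phenyl]-2-hydroxypropyl]-2,2-dimethyl-4H-1,3-dioxin-4-one (racemic) | CC1(C)OC(=O)C=C(CC(O)Cc2cc(OC)cc(OC)c2-c2cc(=O)c3c(C)cc(OC)cc3o2)O1
F10 | step 12 | 2-[3,5-dihydroxy-2-(7-hydroxy-5-methyl-4-oxo-4H-chromen-2-yl)phenyl]acetic acid | Cc1cc(O)cc2oc(-c3c(O)cc(O)cc3CC(=O)O)cc(=O)c12
F11 | step 12 | methoxymethyl 2-[3,5-bis(methoxymethoxy)-2-[7-(methoxymethoxy)-5-methyl-4-oxo-4H-chromen-2-yl]phenyl]acetate | Cc1cc(OCOC)cc2oc(-c3c(OCOC)cc(OCOC)cc3CC(=O)OCOC)cc(=O)c12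
F12 | step 12 | 2-[3,5-bis(methoxymethoxy)-2-[7-(methoxymethoxy)-5-methyl-4-oxo-4H-chromen-2-yl]phenyl]acetic acid | Cc1cc(OCOC)cc2oc(-c3c(OCOC)cc(OCOC)cc3CC(=O)O)cc(=O)c12
F13 | step 12 | 2-[2-[2-(1H-imidazol-1-yl)-2-oxoethyl]-4,6-bis(methoxymethoxy)phenyl]-7-(methoxymethoxy)-5-methyl-4H-chromen-4-one | Cc1cc(OCOC)cc2oc(-c3c(OCOC)cc(OCOC)cc3CC(=O)n3ccnc3)cc(=O)c12
F14 | step 12 | 6-[3-[3,5-bis(methoxymethoxy)-2-[7-(methoxymethoxy)-5-methyl-4-oxo-4H-chromen-2-yl]phenyl]-2-oxopropyl]-2,2-dimethyl-4H-1,3-dioxin-4-one | CC1(C)OC(=O)C=C(CC(=O)Cc2cc(OCOC)cc(OCOC)c2-c2cc(=O)c3c(C)cc(OCOC)cc3o2)O1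
F15 | step 12 | 6-[3,5-bis(methoxymethoxy)-2-[7-(methoxymethoxy)-5-methyl-4-oxo-4H-chromen-2-yl]phenyl]-3,5-dioxohex-1-en-1-one | O=C=CC(=O)CC(=O)Cc1cc(OCOC)cc(OCOC)c1-c1cc(=O)c2c(C)cc(OCOC)cc2o1
F16 | step 12 | 2-[2-[(4-hydroxy-2-oxo-2H-pyran-6-yl)methyl]-4,6-bis(methoxymethoxy)phenyl]-7-(methoxymethoxy)-5-methyl-4H-chromen-4-one | Cc1cc(OCOC)cc2oc(-c3c(OCOC)cc(OCOC)cc3Cc3cc(O)cc(=O)o3)cc(=O)c12
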